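## Analysis of the target

- The target is a 2,2-dimethylchroman. Benzene ring A (C4a, C5, C6, C7, C8, C8a) is fused to dihydropyran ring B (O1, C2, C3, C4) and carries an (E)-styryl group on C5, a free phenol on C7 and a prenyl group on C8; C3 bears a secondary alcohol.
- C3 is the only stereocentre and is R. It has no neighbouring stereocentre to relay from, so its configuration must come from a reagent or catalyst.
- Ring A is pentasubstituted (only C6 carries hydrogen). Its two oxygens flank the prenyl-bearing C8, one of them locked in ring B and the other free, so the two oxygens of a symmetric resorcinol precursor have to be told apart.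
- The prenyl group sits ortho to both oxygens and cyclises onto either under strong acid; together with the stilbene it also rules out hydrogenation and electrophilic oxidants late in the route. The resorcinol ring itself is easily oxidised.
- The difficulty is to combine full regiocontrol on ring A with an isolated carbinol centre next to the quaternary C2, without closing or re-closing ring B under acid.
- The strategy rests on three atoms of ring B. C4 is a benzylic CH2 on C4a, ortho to the oxygen-bearing C8a, which is the imprint of an ortho-quinone methide. C3 with its oxygen is the alpha carbon of an oxygenated ketene. C2 is that ketene's carbonyl carbon, which can later be turned into the gem-dimethyl carbon.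

## Retrosynthetic reasoning

**24 back to 23.** The two O–Si bonds are cut last. Silyl ethers on the C7 and C3 oxygens come off together under conditions that touch neither alkene nor ring B.

**23 back to 20 (through 22 and 21).** Both C2–CH3 bonds are cut, leading back to the lactone carbonyl of 20. One methyl is traced to the exocyclic methylene of enol ether 21 and the other to substitution of the alpha-chloro ether 22 by a methyl–aluminium reagent. This is chosen over double addition of a methyl nucleophile to 20 because that would open the aryl lactone. The ring would then have to be re-closed by ionising a tertiary alcohol under acid, next to a free phenol that has an ortho prenyl group.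

**20 back to 14 and 17 (through 19 and 18).** This is the central disconnection. The C3–C4 and O1–C2 bonds are cut, which removes ring B and the stereocentre in one operation. It leaves the ortho-quinone methide 19 and the silyloxyketene 18, which are set free in the flask from sulfone 14 and acid chloride 17. The cut is made here because these two bonds join a 1,4-oxa-diene to a two-carbon unit at the correct oxidation level. The forward step has to bind 18 to a chiral nucleophilic amine as an enolate, so that the C3–C4 bond forms on one face, and it has to outrun acylation of the phenol.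

**17 back to 15 (through 16).** The acid chloride comes from glycolic acid 15 through its bis-silyl derivative 16, so that no free acid is present when the chloride is made.

**14 back to 11 (through 13 and 12).** The C4–S bond is cut first and then the C4a–C4 bond. The benzylic carbon is a one-carbon electrophile that the free phenol of 11 directs into its only open ortho position as aldehyde 12; reduction gives 13, and a sulfinate salt replaces the hydroxyl. The silyl ether on the other oxygen is kept on purpose. It blocks the para-quinone methide and it leaves only one phenol to direct the formylation.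

**11 back to 10.** One O–Si bond is cut, which leads to the C2-symmetric resorcinol 10. The two phenols are equivalent, so a single silylation distinguishes the future O1 from the C7 oxygen.

**10 back to 7 and 8 (through 9).** The stilbene C=C bond is cut into aldehyde 7 and phosphonate 8. The stabilised phosphonate carbanion gives the E alkene, and the acetal protecting groups of 9 are removed afterwards.

**7 back to 1 and 4 (through 6, 5, 3 and 2).** The bond between C8 and the prenyl CH2 is cut. The position between the two acetal-protected oxygens of 3 is the most acidic ring position, so lithiation gives 5, and alkylation with 4 gives 6. The aldehyde of 1 is masked as an acetal (2, then 3) for this step. The prenyl group is put in before the stilbene because an alkyllithium would add to a stilbene double bond.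

## Alternatives that were turned down

**Alternative 1: folding of an open-chain triketone into ring A.**
- Disconnection: the C4a–C5 bond is cut, and ring A is unfolded into triketone A1. Its C5 is a cinnamoyl carbonyl and its C3 stereocentre sits in an acetonide side chain.
- Forward key step: base promotes aldol attack of the C4a methylene on C5; loss of water and tautomerisation give resorcinol A2.
- For: every substituent of ring A is placed by the chain, so no arene substitution chemistry is needed. The configuration at C3 is fixed earlier by well-understood chemistry and is more secure than a catalyst-controlled enolate face. On this point the alternative is stronger.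
- Against:
  - A1 has four acidic positions, three ketones and an enone. Cyclisation through oxygen to a pyranone, conjugate addition to the cinnamoyl unit and retro-Claisen cleavage all compete with the wanted aldol.
  - Making A1, branched at C8, takes several Claisen-type condensations.
  - A2 still has ring B open. Closing it means ionising C2 from the acetonide under acid, with two free phenols and an ortho prenyl group present. Those are the conditions this skeleton tolerates worst, and five-membered ring closure competes.
- Comparison: the chosen route buys ring A as an arene and closes ring B under basic conditions in the step that sets C3. That replaces the late acid step and is shorter.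

**Alternative 2: alkoxide addition to an aryne, then prenylation at C8.**
- Disconnection: the O1–C8a bond and the bond from C8 to the prenyl CH2 are cut, giving fluoroarene A3 with the complete chiral side chain.
- Forward key step: a lithium amide base converts A3 into the C8–C8a aryne. The tertiary alkoxide adds at C8a, and the C8 aryl anion is passed to copper and alkylated with 4 to give A4.
- For: the route is convergent, the prenyl group arrives last at a position fixed by the aryne, and the two ring oxygens are different from the start. On oxygen differentiation and on certainty of configuration it is as strong or stronger.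
- Against:
  - A3 is a 1,2,3,5-tetrasubstituted fluoroarene that carries a stilbene and a silyloxy alcohol. It needs a long synthesis of its own.
  - In the vicinal silyloxy alkoxide the silyl group can move to the tertiary oxygen. The secondary alkoxide would then add to the aryne and give a five-membered ring.
  - The amide base can add to the aryne.
  - Three organometallic events in one flask must all succeed, and the allylic alkylation can also give the reverse-prenyl isomer.
- Comparison: the chosen route is shorter from a commercial arene, and it makes ring B and C3 in one catalytic step with mild base.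

**Alternative 3: Michael–Claisen annulation onto an alkylidene lactone.**
- Disconnection: the C5–C6 and C8–C8a bonds are cut. Ring A is built from the dienyl lactone A5, which carries C3, and from the methyl ketone A6.
- Forward key step: the kinetic enolate of A6 adds to A5 at C5. The transposed enolate then attacks the lactone carbonyl and closes the carbocycle as dione A7.
- For: the substitution pattern of ring A is fixed by construction. No directed metalation and no differentiation of two phenols are needed. On ring-A regiochemistry it is stronger.
- Against: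
  - A5 is a dienyl acceptor, so addition at the styryl terminus competes with addition at C5.
  - A7 has to be dehydrogenated to the resorcinol. The usual oxidants for that attack the prenyl group and the styryl group.
  - The two stereocentres made in the annulation are destroyed again on aromatisation.
  - The Claisen step opens ring B, which then has to be closed onto a tertiary alcohol under acid, as in alternative 1.
- Comparison: the chosen route needs no oxidation-state change on ring A, keeps ring B closed once it is formed, and is several steps shorter.

Key step: step 12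

## Route

Assumption: which of the two pseudoenantiomeric alkaloids gives 3R with a silyloxyketene cannot be fixed in advance with certainty. O-benzoylquinine is written; the configuration of 20 is to be checked on the first run, and O-benzoylquinidine replaces it, with nothing else changed, should 3S be found.

Step 1
Reactants: 1 3,5-dihydroxybenzaldehyde
Product: 2 3,5-bis(methoxymethoxy)benzaldehyde
Conditions: MOMCl, iPr2NEt, CH2Cl2, 0 °C → rt
Reagents that add atoms: chloromethyl methyl ether, COCCl
Why: O-alkylation of both phenols to methoxymethyl ethers; the two acetal ethers are the paired ortho-directing groups needed in step 3 and are stable to base and organolithium reagents.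

Step 2
Reactants: 2 3,5-bis(methoxymethoxy)benzaldehyde
Product: 3 1-(dimethoxymethyl)-3,5-bis(methoxymethoxy)benzene
Conditions: HC(OMe)3, MeOH, PPTS (cat.), rt
Reagents that add atoms: trimethyl orthoformate, COC(OC)OC
Why: Acid-catalysed acetalisation with the orthoformate as water scavenger masks the aldehyde against n-BuLi; the weak pyridinium acid should not cleave aryl methoxymethyl ethers at room temperature.

Step 3
Reactants: 3 1-(dimethoxymethyl)-3,5-bis(methoxymethoxy)benzene; 4 1-bromo-3-methylbut-2-ene
Product: 7 3,5-bis(methoxymethoxy)-4-(3-methylbut-2-enyl)benzaldehyde, via aryllithium 5 (not isolated), via prenylated dimethyl acetal 6 (not isolated)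
Conditions: n-BuLi, THF, 0 °C; CuBr·SMe2, −78 °C; 4, −78 °C → rt; then PPTS, acetone–H2O, rt
Reagents that add atoms: water, O
Why: Directed ortho-metalation takes the proton flanked by both acetal ethers to give 5; copper-mediated allylic substitution with 4 should favour direct over transposed attack and give 6; mild aqueous acid cleaves the dimethyl acetal and leaves the aryl methoxymethyl ethers.

Step 4
Reactants: 7 3,5-bis(methoxymethoxy)-4-(3-methylbut-2-enyl)benzaldehyde; 8 diethyl benzylphosphonate
Product: 9 1,3-bis(methoxymethoxy)-2-(3-methylbut-2-enyl)-5-[(E)-2-phenylethenyl]benzene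
Conditions: NaH, THF, 0 °C → rt
Reagents that add atoms: none
Why: Horner–Wadsworth–Emmons olefination; a benzylic phosphonate carbanion and an aryl aldehyde give the E stilbene through the more stable anti oxaphosphetane pathway.

Step 5
Reactants: 9 1,3-bis(methoxymethoxy)-2-(3-methylbut-2-enyl)-5-[(E)-2-phenylethenyl]benzene
Product: 10 2-(3-methylbut-2-enyl)-5-[(E)-2-phenylethenyl]benzene-1,3-diol
Conditions: HCl (3 M aq.), MeOH, rt → 40 °C
Reagents that add atoms: none
Why: Acid-catalysed transacetalisation of the methoxymethyl ethers to methanol; at this acidity and temperature the ortho prenyl group should not cyclise onto the freed phenols, which needs stronger acid or heat.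

Step 6
Reactants: 10 2-(3-methylbut-2-enyl)-5-[(E)-2-phenylethenyl]benzene-1,3-diol
Product: 11 2-(3-methylbut-2-enyl)-5-[(E)-2-phenylethenyl]-3-(triisopropylsilyloxy)phenol
Conditions: TIPSCl (1.0 equiv), imidazole, DMF, 0 °C
Reagents that add atoms: triisopropylsilyl chloride, CC(C)[Si](Cl)(C(C)C)C(C)C
Why: Silylation of one of two equivalent phenols; once a bulky silyl group sits next to the prenyl group the remaining hydroxyl is more hindered, which should favour the mono ether, and unreacted 10 and over-silylated material are separated and recycled.

Step 7
Reactants: 11 2-(3-methylbut-2-enyl)-5-[(E)-2-phenylethenyl]-3-(triisopropylsilyloxy)phenol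
Product: 12 2-hydroxy-3-(3-methylbut-2-enyl)-6-[(E)-2-phenylethenyl]-4-(triisopropylsilyloxy)benzaldehyde
Conditions: MgCl2, Et3N, (CH2O)n, MeCN, 70 °C
Reagents that add atoms: paraformaldehyde (formaldehyde), C=O
Why: Magnesium-mediated ortho-formylation (Casnati–Skattebøl): the magnesium phenoxide delivers formaldehyde to the only free ortho position and a second formaldehyde oxidises the hydroxymethyl intermediate; the silylated oxygen cannot direct, so the position para to the phenol stays untouched.

Step 8
Reactants: 12 2-hydroxy-3-(3-methylbut-2-enyl)-6-[(E)-2-phenylethenyl]-4-(triisopropylsilyloxy)benzaldehyde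
Product: 13 2-(hydroxymethyl)-6-(3-methylbut-2-enyl)-3-[(E)-2-phenylethenyl]-5-(triisopropylsilyloxy)phenol
Conditions: NaBH4, THF–MeOH, 0 °C
Reagents that add atoms: none
Why: Hydride reduction of the aldehyde; low temperature and a short reaction time should avoid loss of the silyl group para to the carbonyl and over-reduction through the quinone methide.

Step 9
Reactants: 13 2-(hydroxymethyl)-6-(3-methylbut-2-enyl)-3-[(E)-2-phenylethenyl]-5-(triisopropylsilyloxy)phenol
Product: 14 6-(p-tolylsulfonylmethyl)-2-(3-methylbut-2-enyl)-5-[(E)-2-phenylethenyl]-3-(triisopropylsilyloxy)phenol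
Conditions: p-TolSO2Na, AcOH, CH2Cl2, rt
Reagents that add atoms: sodium p-toluenesulfinate, Cc1ccc(cc1)S(=O)[O-].[Na+]
Why: Mild acid ionises the electron-rich salicyl alcohol to its ortho-quinone methide or benzylic cation, and the sulfinate adds through sulfur to give the thermodynamically preferred sulfone, a bench-stable precursor that releases the methide with base.

Step 10
Reactants: 15 glycolic acid
Product: 16 tert-butyldimethylsilyl (tert-butyldimethylsilyloxy)acetate
Conditions: TBSCl (2.2 equiv), imidazole, DMF, rt
Reagents that add atoms: tert-butyldimethylsilyl chloride, CC(C)(C)[Si](C)(C)Cl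
Why: Silylation of both the hydroxyl and the carboxyl group; the silyl ester is the substrate for acid chloride formation without free acid.

Step 11
Reactants: 16 tert-butyldimethylsilyl (tert-butyldimethylsilyloxy)acetate
Product: 17 (tert-butyldimethylsilyloxy)acetyl chloride
Conditions: (COCl)2, DMF (cat.), CH2Cl2, 0 °C → rt
Reagents that add atoms: oxalyl chloride, ClC(=O)C(Cl)=O
Why: The chloroiminium species from oxalyl chloride and DMF converts a silyl ester directly into the acid chloride with loss of the silyl chloride; no hydrogen chloride is set free, so the silyl ether survives.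

Step 12
Reactants: 14 6-(p-tolylsulfonylmethyl)-2-(3-methylbut-2-enyl)-5-[(E)-2-phenylethenyl]-3-(triisopropylsilyloxy)phenol; 17 (tert-butyldimethylsilyloxy)acetyl chloride
Product: 20 (3R)-3-(tert-butyldimethylsilyloxy)-8-(3-methylbut-2-enyl)-5-[(E)-2-phenylethenyl]-7-(triisopropylsilyloxy)chroman-2-one, via silyloxyketene 18 (not isolated), via ortho-quinone methide 19 (not isolated)
Conditions: O-benzoylquinine (15 mol%), iPr2NEt (3.5 equiv), toluene, −30 °C; 17 (2 equiv) added over 6 h; then 0 °C
Reagents that add atoms: none
Why: Proposed new method: iPr2NEt deprotonates the phenol of 14 and loss of p-toluenesulfinate gives 19, while 17 is dehydrochlorinated to 18, which the quinuclidine nitrogen of the alkaloid captures as a zwitterionic acylammonium enolate; the enolate carbon adds to the exocyclic CH2 of 19 (C3–C4), ring A regains aromaticity, and the phenoxide attacks the acylammonium carbon (O1–C2) and releases the catalyst. The closest known reaction types are the formal [4+2] reactions of alkaloid-bound ketene enolates from acid chlorides with ortho-quinones and ortho-quinone imides, and the annulations of azolium- or ammonium-bound enolates with ortho-quinone methides released in the flask; joining the two, with a silyloxyketene and a methide unsubstituted at its CH2, is the unproven part. Ring B closes by 6-exo-trig acyl transfer of the phenoxide onto the acylammonium carbonyl, so the process is a stepwise conjugate addition and lactonisation and not a concerted cycloaddition. C3 is the only new stereocentre and is controlled by the catalyst: the benzoate and the quinoline of the alkaloid cover one face of the planar enolate, and 19, whose CH2 terminus has no faces to distinguish, is taken up on the open face. The step needs C-alkylation of the enolate to win over O-acylation of the phenol of 14; slow addition of 17 keeps acylating species scarce, and the silyloxy donor para to the benzylic carbon speeds the ionisation to 19. Regioselectivity is fixed by the substrate, since only attack at the CH2 restores the aromatic ring and the silyl ether on the C7 oxygen excludes a para-quinone methide.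

Step 13
Reactants: 20 (3R)-3-(tert-butyldimethylsilyloxy)-8-(3-methylbut-2-enyl)-5-[(E)-2-phenylethenyl]-7-(triisopropylsilyloxy)chroman-2-one
Product: 21 (3R)-3-(tert-butyldimethylsilyloxy)-2-methylidene-8-(3-methylbut-2-enyl)-5-[(E)-2-phenylethenyl]-7-(triisopropylsilyloxy)chroman
Conditions: Cp2Ti(CH3)2, toluene, 65 °C, dark
Reagents that add atoms: dimethyltitanocene, [CH3-].[CH3-].[Ti+4].c1cc[cH-]c1.c1cc[cH-]c1
Why: Petasis methylenation: the titanocene methylidene formed on heating adds to the lactone carbonyl and the oxatitanacyclobutane collapses to the enol ether; the reagent is not basic enough to epimerise C3, does not open the aryl lactone, and reacts far more slowly with the internal alkenes.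

Step 14
Reactants: 21 (3R)-3-(tert-butyldimethylsilyloxy)-2-methylidene-8-(3-methylbut-2-enyl)-5-[(E)-2-phenylethenyl]-7-(triisopropylsilyloxy)chroman
Product: 23 (3R)-3-(tert-butyldimethylsilyloxy)-2,2-dimethyl-8-(3-methylbut-2-enyl)-5-[(E)-2-phenylethenyl]-7-(triisopropylsilyloxy)chroman, via 2-chloro-2-methylchroman 22 (not isolated)
Conditions: HCl (1.0 equiv, in Et2O), CH2Cl2, −78 °C; then Al(CH3)3, −78 → −20 °C
Reagents that add atoms: trimethylaluminium, C[Al](C)C
Why: Markovnikov protonation of the enol ether, which is far more basic than the prenyl and stilbene alkenes, gives the alpha-chloro ether 22; Al(CH3)3 abstracts chloride and transfers methyl to the oxocarbenium carbon, the known C-methylation of ketal-level electrophiles. Once the aluminium reagent is present no proton source remains, so C3 cannot be scrambled by reprotonation, and C2 is not a stereocentre in 23.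

Step 15
Reactants: 23 (3R)-3-(tert-butyldimethylsilyloxy)-2,2-dimethyl-8-(3-methylbut-2-enyl)-5-[(E)-2-phenylethenyl]-7-(triisopropylsilyloxy)chroman
Product: 24 (3R)-2,2-dimethyl-8-(3-methylbut-2-enyl)-5-[(E)-2-phenylethenyl]chroman-3,7-diol
Conditions: TBAF, THF, 0 °C → rt
Reagents that add atoms: none
Why: Fluoride cleaves the aryl silyl ether and the secondary alkyl silyl ether; the conditions leave the prenyl group, the stilbene and ring B untouched, and C3 is not involved.

## Compound list

1 | 3,5-dihydroxybenzaldehyde | O=Cc1cc(O)cc(O)c1 | starting material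
2 | 3,5-bis(methoxymethoxy)benzaldehyde | COCOc1cc(C=O)cc(OCOC)c1 | intermediate
3 | 1-(dimethoxymethyl)-3,5-bis(methoxymethoxy)benzene | COCOc1cc(C(OC)OC)cc(OCOC)c1 | intermediate
4 | 1-bromo-3-methylbut-2-ene | CC(C)=CCBr | starting material
5 | [4-(dimethoxymethyl)-2,6-bis(methoxymethoxy)phenyl]lithium | [Li]c1c(OCOC)cc(C(OC)OC)cc1OCOC | intermediate
6 | 5-(dimethoxymethyl)-1,3-bis(methoxymethoxy)-2-(3-methylbut-2-enyl)benzene | COCOc1cc(C(OC)OC)cc(OCOC)c1CC=C(C)C | intermediate
7 | 3,5-bis(methoxymethoxy)-4-(3-methylbut-2-enyl)benzaldehyde | COCOc1cc(C=O)cc(OCOC)c1CC=C(C)C | intermediate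
8 | diethyl benzylphosphonate | CCOP(=O)(Cc1ccccc1)OCC | starting material
9 | 1,3-bis(methoxymethoxy)-2-(3-methylbut-2-enyl)-5-[(E)-2-phenylethenyl]benzene | CC(C)=CCc1c(OCOC)cc(/C=C/c2ccccc2)cc1OCOC | intermediate
10 | 2-(3-methylbut-2-enyl)-5-[(E)-2-phenylethenyl]benzene-1,3-diol | CC(C)=CCc1c(O)cc(/C=C/c2ccccc2)cc1O | intermediate
11 | 2-(3-methylbut-2-enyl)-5-[(E)-2-phenylethenyl]-3-(triisopropylsilyloxy)phenol | CC(C)=CCc1c(O)cc(/C=C/c2ccccc2)cc1O[Si](C(C)C)(C(C)C)C(C)C | intermediate
12 | 2-hydroxy-3-(3-methylbut-2-enyl)-6-[(E)-2-phenylethenyl]-4-(triisopropylsilyloxy)benzaldehyde | CC(C)=CCc1c(O[Si](C(C)C)(C(C)C)C(C)C)cc(/C=C/c2ccccc2)c(C=O)c1O | intermediate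
13 | 2-(hydroxymethyl)-6-(3-methylbut-2-enyl)-3-[(E)-2-phenylethenyl]-5-(triisopropylsilyloxy)phenol | CC(C)=CCc1c(O[Si](C(C)C)(C(C)C)C(C)C)cc(/C=C/c2ccccc2)c(CO)c1O | intermediate
14 | 6-(p-tolylsulfonylmethyl)-2-(3-methylbut-2-enyl)-5-[(E)-2-phenylethenyl]-3-(triisopropylsilyloxy)phenol | CC(C)=CCc1c(O[Si](C(C)C)(C(C)C)C(C)C)cc(/C=C/c2ccccc2)c(CS(=O)(=O)c2ccc(C)cc2)c1O | intermediate
15 | glycolic acid | OCC(=O)O | starting material
16 | tert-butyldimethylsilyl (tert-butyldimethylsilyloxy)acetate | CC(C)(C)[Si](C)(C)OCC(=O)O[Si](C)(C)C(C)(C)C | intermediate
17 | (tert-butyldimethylsilyloxy)acetyl chloride | CC(C)(C)[Si](C)(C)OCC(Cl)=O | intermediate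
18 | (tert-butyldimethylsilyloxy)ketene | CC(C)(C)[Si](C)(C)OC=C=O | intermediate
19 | 6-methylidene-2-(3-methylbut-2-enyl)-5-[(E)-2-phenylethenyl]-3-(triisopropylsilyloxy)cyclohexa-2,4-dien-1-one | CC(C)=CCC1=C(O[Si](C(C)C)(C(C)C)C(C)C)C=C(/C=C/c2ccccc2)C(=C)C1=O | intermediate
20 | (3R)-3-(tert-butyldimethylsilyloxy)-8-(3-methylbut-2-enyl)-5-[(E)-2-phenylethenyl]-7-(triisopropylsilyloxy)chroman-2-one | CC(C)=CCc1c(O[Si](C(C)C)(C(C)C)C(C)C)cc(/C=C/c2ccccc2)c2c1OC(=O)[C@H](O[Si](C)(C)C(C)(C)C)C2 | intermediate
21 | (3R)-3-(tert-butyldimethylsilyloxy)-2-methylidene-8-(3-methylbut-2-enyl)-5-[(E)-2-phenylethenyl]-7-(triisopropylsilyloxy)chroman | CC(C)=CCc1c(O[Si](C(C)C)(C(C)C)C(C)C)cc(/C=C/c2ccccc2)c2c1OC(=C)[C@H](O[Si](C)(C)C(C)(C)C)C2 | intermediate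
22 | (3R)-3-(tert-butyldimethylsilyloxy)-2-chloro-2-methyl-8-(3-methylbut-2-enyl)-5-[(E)-2-phenylethenyl]-7-(triisopropylsilyloxy)chroman, both C2 epimers | CC(C)=CCc1c(O[Si](C(C)C)(C(C)C)C(C)C)cc(/C=C/c2ccccc2)c2c1OC(C)(Cl)[C@H](O[Si](C)(C)C(C)(C)C)C2 | intermediate
23 | (3R)-3-(tert-butyldimethylsilyloxy)-2,2-dimethyl-8-(3-methylbut-2-enyl)-5-[(E)-2-phenylethenyl]-7-(triisopropylsilyloxy)chroman | CC(C)=CCc1c(O[Si](C(C)C)(C(C)C)C(C)C)cc(/C=C/c2ccccc2)c2c1OC(C)(C)[C@H](O[Si](C)(C)C(C)(C)C)C2 | intermediate
24 | (3R)-2,2-dimethyl-8-(3-methylbut-2-enyl)-5-[(E)-2-phenylethenyl]chroman-3,7-diol | CC(C)=CCc1c(O)cc(/C=C/c2ccccc2)c2c1OC(C)(C)[C@H](O)C2 | target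

## Step count and least certain steps

Total: 15 steps. Longest linear sequence: 13 steps (steps 1 to 9 and 12 to 15); steps 10 and 11 are the side branch to 17.

**Step 12 (key step, proposed new method).**
- Most likely failure: acyl transfer from 17 or 18 to the phenoxide of 14 outruns loss of sulfinate. Once the phenol is acylated it can no longer release 19.
- If enolate supply is too slow, 19 dimerises instead.
- Further concerns are poor facial selectivity with the silyloxy-substituted enolate and base-induced loss of configuration at the acidic C3 of 20.
- Fallback, known chemistry throughout, setting out from 11 and returning at 24: 11 is condensed with 3-methylbut-2-enal (PhB(OH)2, AcOH, toluene, reflux). Ortho C-alkylation, dehydration and oxa-electrocyclisation should give 2,2-dimethyl-8-(3-methylbut-2-enyl)-5-[(E)-2-phenylethenyl]-7-(triisopropylsilyloxy)-2H-chromene F1. Jacobsen epoxidation follows, with (R,R)-N,N′-bis(3,5-di-tert-butylsalicylidene)cyclohexane-1,2-diaminomanganese chloride (a salen complex of trivalent manganese) and buffered NaOCl. By analogy with the parent 2,2-dimethylchromenes it is expected to give (3R,4R)-3,4-epoxy-2,2-dimethyl-8-(3-methylbut-2-enyl)-5-[(E)-2-phenylethenyl]-7-(triisopropylsilyloxy)chroman F2; the cis, aryl-conjugated chromene alkene is the preferred substrate of this catalyst over the trans stilbene and the prenyl group. LiAlH4 in THF opens the epoxide at the benzylic C4 to (3R)-2,2-dimethyl-8-(3-methylbut-2-enyl)-5-[(E)-2-phenylethenyl]-7-(triisopropylsilyloxy)chroman-3-ol F3, and TBAF then gives 24.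

**Step 14.**
- Most likely failure: the oxocarbenium ion loses the C3 proton to give the ring-internal enol ether. This costs material, and it costs configuration if any acid remains to reprotonate.
- Excess HCl can also add to the prenyl group.
- Fallback without a Brønsted acid, setting out from 21 and returning at 23: PhSeCl adds to the enol ether at −78 °C, selenium on the terminal carbon and chloride on C2. This gives (3R)-3-(tert-butyldimethylsilyloxy)-2-chloro-8-(3-methylbut-2-enyl)-5-[(E)-2-phenylethenyl]-2-(phenylselanylmethyl)-7-(triisopropylsilyloxy)chroman F4, which is not isolated. Al(CH3)3 replaces the chloride by methyl to give (3R)-3-(tert-butyldimethylsilyloxy)-2-methyl-8-(3-methylbut-2-enyl)-5-[(E)-2-phenylethenyl]-2-(phenylselanylmethyl)-7-(triisopropylsilyloxy)chroman F5. Bu3SnH with AIBN in toluene at 80 °C then reduces the C–Se bond, which gives the second methyl group of 23.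

**Step 6.**
- Most likely failure: silylation of two equivalent phenols gives the mono ether together with diol and bis ether, so throughput depends on recycling.
- Fallback that breaks the symmetry by C–C bond formation, setting out from 10 and returning at 12: magnesium-mediated formylation of 10 (MgCl2, Et3N, (CH2O)n, one position only) gives 2,4-dihydroxy-3-(3-methylbut-2-enyl)-6-[(E)-2-phenylethenyl]benzaldehyde F6. Its hydroxyl ortho to the aldehyde is tied up in a hydrogen bond, so TIPSCl and imidazole should silylate the other one and give 12.

**Step 9.**
- Most likely failure: the very electron-rich benzylic cation or methide from 13 alkylates the ring of a second molecule, giving oligomers, faster than it is captured by sulfinate.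
- Loss of the benzylic oxygen by over-reduction in step 8 belongs to the same weakness.
- Fallback that avoids 12 and 13, setting out from 11 and returning at 14: a phenolic Mannich reaction (aqueous CH2O, Me2NH, EtOH) gives 2-[(dimethylamino)methyl]-6-(3-methylbut-2-enyl)-3-[(E)-2-phenylethenyl]-5-(triisopropylsilyloxy)phenol F7. MeI converts it into the trimethylammonium iodide F8. Warming F8 with p-TolSO2Na in MeCN expels trimethylamine through 19, and sulfinate addition gives 14.

**Step 3.**
- Most likely failure: allylic transposition in the coupling with 4 gives the reverse-prenyl isomer, or metalation of 3 is incomplete.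
- Fallback that removes the regiochemical question, setting out from 3 (through 5) and returning at 7: 5 is alkylated with allyl bromide (CuBr·SMe2) to 2-allyl-5-(dimethoxymethyl)-1,3-bis(methoxymethoxy)benzene F9. The same acidic work-up gives 4-allyl-3,5-bis(methoxymethoxy)benzaldehyde F10. Cross-metathesis of F10 with 2-methylbut-2-ene and the second-generation Grubbs catalyst, (H2IMes)(PCy3)Cl2Ru=CHPh, gives 7.

## Further compounds

F1 | step 12 | 2,2-dimethyl-8-(3-methylbut-2-enyl)-5-[(E)-2-phenylethenyl]-7-(triisopropylsilyloxy)-2H-chromene | CC(C)=CCc1c(O[Si](C(C)C)(C(C)C)C(C)C)cc(/C=C/c2ccccc2)c2c1OC(C)(C)C=C2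
F2 | step 12 | (3R,4R)-3,4-epoxy-2,2-dimethyl-8-(3-methylbut-2-enyl)-5-[(E)-2-phenylethenyl]-7-(triisopropylsilyloxy)chroman | CC(C)=CCc1c(O[Si](C(C)C)(C(C)C)C(C)C)cc(/C=C/c2ccccc2)c2c1OC(C)(C)[C@@H]1O[C@H]21
F3 | step 12 | (3R)-2,2-dimethyl-8-(3-methylbut-2-enyl)-5-[(E)-2-phenylethenyl]-7-(triisopropylsilyloxy)chroman-3-ol | CC(C)=CCc1c(O[Si](C(C)C)(C(C)C)C(C)C)cc(/C=C/c2ccccc2)c2c1OC(C)(C)[C@H](O)C2
F4 | step 14 | (3R)-3-(tert-butyldimethylsilyloxy)-2-chloro-8-(3-methylbut-2-enyl)-5-[(E)-2-phenylethenyl]-2-(phenylselanylmethyl)-7-(triisopropylsilyloxy)chroman, both C2 epimers | CC(C)=CCc1c(O[Si](C(C)C)(C(C)C)C(C)C)cc(/C=C/c2ccccc2)c2c1OC(Cl)(C[Se]c1ccccc1)[C@H](O[Si](C)(C)C(C)(C)C)C2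
F5 | step 14 | (3R)-3-(tert-butyldimethylsilyloxy)-2-methyl-8-(3-methylbut-2-enyl)-5-[(E)-2-phenylethenyl]-2-(phenylselanylmethyl)-7-(triisopropylsilyloxy)chroman, both C2 epimers | CC(C)=CCc1c(O[Si](C(C)C)(C(C)C)C(C)C)cc(/C=C/c2ccccc2)c2c1OC(C)(C[Se]c1ccccc1)[C@H](O[Si](C)(C)C(C)(C)C)C2
F6 | step 6 | 2,4-dihydroxy-3-(3-methylbut-2-enyl)-6-[(E)-2-phenylethenyl]benzaldehyde | CC(C)=CCc1c(O)cc(/C=C/c2ccccc2)c(C=O)c1O
F7 | step 9 | 2-[(dimethylamino)methyl]-6-(3-methylbut-2-enyl)-3-[(E)-2-phenylethenyl]-5-(triisopropylsilyloxy)phenol | CC(C)=CCc1c(O[Si](C(C)C)(C(C)C)C(C)C)cc(/C=C/c2ccccc2)c(CN(C)C)c1O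
F8 | step 9 | [2-hydroxy-3-(3-methylbut-2-enyl)-6-[(E)-2-phenylethenyl]-4-(triisopropylsilyloxy)phenyl]methyl-trimethylammonium iodide | CC(C)=CCc1c(O[Si](C(C)C)(C(C)C)C(C)C)cc(/C=C/c2ccccc2)c(C[N+](C)(C)C)c1O.[I-]
F9 | step 3 | 2-allyl-5-(dimethoxymethyl)-1,3-bis(methoxymethoxy)benzene | COCOc1cc(C(OC)OC)cc(OCOC)c1CC=C
F10 | step 3 | 4-allyl-3,5-bis(methoxymethoxy)benzaldehyde | COCOc1cc(C=O)cc(OCOC)c1CC=C
A1 | alternative 1 | (6E)-1-[(4R)-2,2,5,5-tetramethyl-1,3-dioxolan-4-yl]-4-(3-methylbut-2-enyl)-7-phenylhept-6-ene-3,5-dione carrying the third ketone as written (open-chain triketone) | CC(C)=CCC(C(=O)CC(=O)/C=C/c1ccccc1)C(=O)CC[C@H]1OC(C)(C)OC1(C)C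
A2 | alternative 1 | 2-(3-methylbut-2-enyl)-5-[(E)-2-phenylethenyl]-4-{[(4R)-2,2,5,5-tetramethyl-1,3-dioxolan-4-yl]methyl}benzene-1,3-diol | CC(C)=CCc1c(O)cc(/C=C/c2ccccc2)c(C[C@H]2OC(C)(C)OC2(C)C)c1O
A3 | alternative 2 | (3R)-3-(tert-butyldimethylsilyloxy)-4-[2-fluoro-4-(methoxymethoxy)-6-[(E)-2-phenylethenyl]phenyl]-2-methylbutan-2-ol | COCOc1cc(F)c(C[C@@H](O[Si](C)(C)C(C)(C)C)C(C)(C)O)c(/C=C/c2ccccc2)c1
A4 | alternative 2 | (3R)-3-(tert-butyldimethylsilyloxy)-7-(methoxymethoxy)-2,2-dimethyl-8-(3-methylbut-2-enyl)-5-[(E)-2-phenylethenyl]chroman | CC(C)=CCc1c(OCOC)cc(/C=C/c2ccccc2)c2c1OC(C)(C)[C@H](O[Si](C)(C)C(C)(C)C)C2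
A5 | alternative 3 | (3E,5R)-5-(tert-butyldimethylsilyloxy)-6,6-dimethyl-3-[(E)-3-phenylprop-2-enylidene]oxan-2-one | O=C1OC(C)(C)[C@H](O[Si](C)(C)C(C)(C)C)C/C1=C\C=C\c1ccccc1
A6 | alternative 3 | 6-methylhept-5-en-2-one | CC(=O)CCC=C(C)C
A7 | alternative 3 | 2-(3-methylbut-2-enyl)-5-[(E)-2-phenylethenyl]cyclohexane-1,3-dione with the (2R)-2-(tert-butyldimethylsilyloxy)-3-hydroxy-3-methylbutyl chain on C4, trans, as one enol | CC(C)=CCC1=C(O)C[C@@H](/C=C/c2ccccc2)[C@H](C[C@@H](O[Si](C)(C)C(C)(C)C)C(C)(C)O)C1=O
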